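**Plan**

1. Numbering: C1 acyl bridgehead, C2–C3–C4 enolised diketone bridge, C5 prenyl bridgehead, C6 CH2, C7 prenyl CH, C8 methyl/homoprenyl carbon, C9 bridge ketone; ring A = C1–C2–C3–C4–C5–C9, ring B = C1–C8–C7–C6–C5–C9.
2. Enabling feature: ring A has oxygen on C9 and C4 (1,3 across C5) and the acyl-bearing C1 next to C9, the imprint of a [4+2] adduct of a 1,3-dioxygenated diene C9=C5–C4=C3 and an acyl alkene C1=C2; C5 and C1 are also the ends of the C6–C7–C8 bridge of ring B, so one cycloaddition can close both rings.
3. Retrosynthetic cuts, in order: the C2 oxygen and the C5–prenyl bond; then C2–C3 and C1–C9 together (type 2 intramolecular Diels–Alder of an acyclic diene–enone); then in the chain C1–C(acyl), C5–C6 and last C7–C8.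
4. Forward: geranyl ester → ester-enolate Claisen (C7–C8) → vinyl group to C1 enol triflate → C5–C6 by acetoacetate alkylation → acyl carbon onto C1 → oxidation and silylation to the bis(silyloxy)diene enone → one thermal step closes ring A and ring B → C5 prenylation, then oxidation at C2 and C9.
5. Stereochemistry: C7 and C8 from the chair transition state of the Claisen step, made enantioselective by a chiral boron controller; C1 from the tether conformation in the cycloaddition; C5 is then fixed by the bicycle; carbinol centres at C9, C2 and in the chain are transient.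

Key step: step 12

Assumption: with i-Pr2NEt in CH2Cl2 the (R,R)-controller is taken to give the enolate geometry and facial sense that lead to (2R,3S)-6; if either proves opposite, the amine/solvent pair or the antipodal controller is exchanged and nothing else changes.

**Route**

Step 1
Reactants: 1 geraniol; 2 5-methylhex-4-enoic acid
Product: 3 geranyl 5-methylhex-4-enoate
Conditions: DCC, DMAP (cat.), CH2Cl2, 0 °C → rt
Reagents that add atoms: none
Why: Steglich esterification of a primary allylic alcohol with an unhindered acid runs under neutral conditions that leave the (E)-alkene and the trisubstituted alkenes untouched.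

Step 2
Reactants: 3 geranyl 5-methylhex-4-enoate
Product: 7 methyl (2R,3S)-3-ethenyl-3,7-dimethyl-2-(3-methylbut-2-en-1-yl)oct-6-enoate, via boron ketene acetal 4 (not isolated), via O-boryl carboxylate 5 (not isolated), via carboxylic acid 6 (not isolated)
Conditions: (1R,2R)-N,N'-bis[3,5-bis(trifluoromethyl)benzenesulfonyl]-1,2-diphenylethane-1,2-diamine, BBr3, CH2Cl2 (gives the B-bromodiazaborolidine); then 3, i-Pr2NEt, CH2Cl2, −78 °C, then −20 → 4 °C; aqueous work-up (bis-sulfonamide recovered); crude acid, Me3SiCHN2, PhMe/MeOH, 0 °C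
Reagents that add atoms: trimethylsilyldiazomethane, C[Si](C)(C)C=[N+]=[N-]
Why: Enantioselective ester-enolate Claisen (Ireland–Claisen type) rearrangement through a chair transition state, in which the (E)-alkene places homoprenyl pseudo-equatorial and methyl pseudo-axial at C8, the enolate with the prenyl CH2 cis to the O–B oxygen places prenyl pseudo-equatorial at C7 (this fixes the relative configuration), and the C2-symmetric diamine on boron selects the enolate face and so the absolute configuration, after which O-methylation of the crude acid gives the ester.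

Step 3
Reactants: 7 methyl ester
Product: 8 methyl (2R,3R)-3-acetyl-3,7-dimethyl-2-(3-methylbut-2-en-1-yl)oct-6-enoate (vinyl group now the C1 acetyl)
Conditions: PdCl2 (10 mol %), CuCl, O2 (1 atm), DMF/H2O, rt
Reagents that add atoms: water, O
Why: Wacker–Tsuji oxidation converts only the monosubstituted alkene, at its internal carbon, because trisubstituted alkenes are not oxidised by divalent palladium under these conditions.

Step 4
Reactants: 8 methyl ketone
Product: 10 enol triflate (C1 as C(OSO2CF3)=CH2, C6 still the methyl ester), via potassium enolate 9 (not isolated)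
Conditions: KN(SiMe3)2, THF, −78 °C; then PhNTf2, −78 → 0 °C
Reagents that add atoms: N-phenylbis(trifluoromethanesulfonimide), O=S(=O)(N(c1ccccc1)S(=O)(=O)C(F)(F)F)C(F)(F)F
Why: The ketone can enolise only at its methyl group (C8 is quaternary and the tertiary ester α-hydrogen at C7 is far less acidic), and O-sulfonylation of that enolate is a standard enol triflate synthesis.

Step 5
Reactants: 10 enol triflate ester
Product: 11 primary alcohol (C6 as CH2OH)
Conditions: i-Bu2AlH (2.5 equiv), CH2Cl2, −78 → 0 °C; Rochelle salt work-up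
Reagents that add atoms: none
Why: Aluminium hydride reduction of a methyl ester to the primary alcohol is routine and leaves the enol triflate and the alkenes intact.

Step 6
Reactants: 11 primary alcohol
Product: 12 primary iodide (C6 as CH2I)
Conditions: I2, PPh3, imidazole, CH2Cl2, 0 °C → rt
Reagents that add atoms: iodine, II
Why: Appel-type iodination proceeds through the alkoxyphosphonium salt at the primary carbon and does not touch the neighbouring C7 centre.

Step 7
Reactants: 12 primary iodide; 13 ethyl acetoacetate
Product: 15 keto ester (C5 carries acetyl and CO2Et; epimers at C5), via sodium acetoacetate enolate 14 (not isolated)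
Conditions: 13 (3 equiv), NaH, DMF, 0 °C → rt; then 12, 60 °C
Reagents that add atoms: none
Why: Acetoacetic ester alkylation (SN2 at the primary iodide by the stabilised enolate) forms C5–C6 at the central carbon without any risk to C7, and the new C5 centre may be a mixture because it becomes sp2 in step 11.

Step 8
Reactants: 15 keto ester
Product: 16 1,3-diol (C9 as CH2OH, C4 as CH(OH)CH3; diastereomer mixture)
Conditions: LiBH4, THF/MeOH, 0 °C → rt
Reagents that add atoms: none
Why: LiBH4 reduces both carbonyl groups of a β-keto ester to the 1,3-diol and is mild enough to spare the enol triflate.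

Step 9
Reactants: 16 1,3-diol; 17 isobutyraldehyde
Product: 18 triol (C1 as C(=CH2)CH(OH)i-Pr)
Conditions: CrCl2 (5 equiv), NiCl2 (2 mol %), 17 (3 equiv), DMF, rt
Reagents that add atoms: none
Why: Nozaki–Hiyama–Kishi coupling turns the enol triflate into an alkenylchromium species that adds to the aldehyde and tolerates free hydroxyl groups, and the new carbinol configuration is irrelevant because it is oxidised next.

Step 10
Reactants: 18 triol
Product: 19 2-formyl ketone enone (C9 aldehyde, C4 methyl ketone, C1 α-methylene isopropyl ketone; enolised at C9)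
Conditions: Dess–Martin periodinane (4.5 equiv), NaHCO3, CH2Cl2, 0 °C → rt; taken on at once
Reagents that add atoms: none
Why: Dess–Martin oxidation converts all three carbinols in one amine-free operation, so the enolised 2-formyl ketone has little chance to add in Michael fashion to the newly formed α-methylene ketone.

Step 11
Reactants: 19 2-formyl ketone enone
Product: 20 acyclic bis(triethylsilyloxy)diene enone, diene C9H(OSiEt3)=C5–C4(OSiEt3)=C3H2 with (E)-C9=C5
Conditions: Et3SiOTf (2.4 equiv), Et3N (4 equiv), Et2O, −78 → −20 °C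
Reagents that add atoms: triethylsilyl trifluoromethanesulfonate, CC[Si](CC)(CC)OS(=O)(=O)C(F)(F)F
Why: Soft enolisation and O-silylation first capture the formyl enol as the (E)-silyloxymethylene ketone (silyloxy trans to the acetyl carbon) and then enolise the remaining methyl ketone to the 2-silyloxy diene, while the hindered isopropyl ketone reacts more slowly.

Step 12
Reactants: 20 bis(silyloxy)diene enone
Product: 21 bicyclo[3.3.1]nonene with C4=C5 bridgehead triethylsilyl enol ether, C9–OSiEt3 cis to C8, C1 isobutyryl
Conditions: degassed PhMe (0.005 M), 2,6-di-tert-butyl-4-methylphenol (0.1 equiv), propylene oxide (acid scavenger), silylated sealed tube, 170–190 °C; concentrated and used crude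
Reagents that add atoms: none
Why: Proposed new method: a thermal, asynchronous [4+2] cycloaddition in which the nucleophilic diene terminus C3 bonds first to the unhindered enone β-carbon C2 and the silyloxy-bearing terminus C9 then closes onto the fully substituted α-carbon C1, the closest known reaction type being the type 2 intramolecular Diels–Alder reaction of 2-tethered dienes, which gives bridgehead alkenes down to a three-atom tether but has not been run with a 1,1-disubstituted dienophile carbon flanked by a quaternary centre. Ring A closes as the cyclohexene of the cycloaddition (bonds C2–C3 and C1–C9), and ring B closes in the same event through C1–C9 as a six-membered carbocycle bridged by the C6–C7–C8 tether (endo to the diene C9=C5 bond, exo to C1=C2), which leaves the C4=C5 bridgehead enol ether. The new centre C1 is set by the resident C7 and C8 centres through a chair-like tether with C7 prenyl and C8 homoprenyl pseudo-equatorial and C8 methyl pseudo-axial, while C9 follows from the (E)-silyloxy terminus (OSiEt3 cis to C8) and is erased when C9 becomes a ketone. Regiochemistry needs only the tether, which permits the bridged mode alone, and it is reinforced by matched polarity (donors on C4 and C9, acceptor on C1). Chemoselectivity over the three isolated trisubstituted alkenes rests on this push–pull pairing, and the geminal substitution at C8 favours the folded conformer. The strain of the bridgehead alkene is acceptable because it is spent in the next step, and the β-silyloxy group on C9 cannot eliminate since that would need a double bond to the one-carbon bridge.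

Step 13
Reactants: 21 bridgehead silyl enol ether; 22 prenyl bromide
Product: 23 C5-prenyl C4 ketone (C9–OSiEt3 retained)
Conditions: 22 (5 equiv), (Me2N)3S+ Me3SiF2− (1.1 equiv), THF, −78 → −30 °C
Reagents that add atoms: none
Why: Fluoride cleavage of the silyl enol ether releases the enolate regiospecifically at C5, and its C-alkylation by the allylic bromide present in excess (regiospecific enolate alkylation, as in bridgehead prenylations of bicyclo[3.3.1]nonanones) relieves the bridgehead strain, can occur only at the exo position of C5 so that no stereochemical choice arises, and spares the hindered alkyl silyl ether at C9.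

Step 14
Reactants: 23 C4 ketone
Product: 25 C2=C3 enone, via trimethylsilyl enol ether 24 (not isolated)
Conditions: Me3SiCl, LiN(i-Pr)2, THF, −78 °C (in situ quench); then Pd(OAc)2 (1.1 equiv), MeCN, rt
Reagents that add atoms: none
Why: Saegusa–Ito dehydrogenation works here because the C4 ketone can enolise only towards C3 (C5 is quaternary and the isopropyl methine of the C1 acyl group is far more hindered), and palladium diacetate turns the silyl enol ether into the enone by β-hydride elimination.

Step 15
Reactants: 25 enone
Product: 27 β-hydroxy ketone (C2 carbinol, configuration not defined), via pinacol boronate 26 (not isolated)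
Conditions: CuCl (5 mol %), NaOt-Bu (10 mol %), bis[2-(diphenylphosphino)phenyl] ether (5 mol %), B2pin2 (1.2 equiv), MeOH (2 equiv), THF, rt; then NaBO3·4H2O, THF/H2O, rt
Reagents that add atoms: sodium perborate tetrahydrate, O[B-]1(O)OO[B-](O)(O)OO1.[Na+].[Na+]
Why: Copper-catalysed conjugate borylation places boron on the enone β-carbon C2 and mild perborate oxidation of the C–B bond gives the carbinol, whose configuration does not matter because C2 ends as a carbonyl group.

Step 16
Reactants: 27 β-hydroxy ketone
Product: 28 diol (C2–OH and C9–OH)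
Conditions: HF·pyridine, pyridine, THF, 0 °C → rt
Reagents that add atoms: none
Why: Acidic fluoride removes the hindered secondary triethylsilyl ether without forming the C9 alkoxide, which under basic conditions could open the bicycle by retro-aldol cleavage.

Step 17
Reactants: 28 diol
Product: 29 target
Conditions: Dess–Martin periodinane (3 equiv), NaHCO3, CH2Cl2, rt
Reagents that add atoms: none
Why: Dess–Martin oxidation of both secondary alcohols should give the C9 ketone and the C2/C4 β-diketone, which enolises to the vinylogous acid drawn for the target (in equilibrium with its enol tautomer), while C1, C5 and C8 are quaternary and C7 has no adjacent carbonyl, so no centre can epimerise.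

**Compound list**

1 | geraniol, (2E)-3,7-dimethylocta-2,6-dien-1-ol | CC(C)=CCC/C(C)=C/CO | starting material
2 | 5-methylhex-4-enoic acid | CC(C)=CCCC(=O)O | starting material
3 | (2E)-3,7-dimethylocta-2,6-dien-1-yl 5-methylhex-4-enoate | CC(C)=CCC/C(C)=C/COC(=O)CCC=C(C)C | intermediate
4 | boron ketene acetal of 3 (O-geranyl, O-[(4R,5R)-diazaborolidin-2-yl], prenyl CH2 cis to O–B) | CC(C)=CCC/C(C)=C/CO/C(OB1N(S(=O)(=O)c2cc(cc(c2)C(F)(F)F)C(F)(F)F)[C@H](c2ccccc2)[C@@H](c2ccccc2)N1S(=O)(=O)c1cc(cc(c1)C(F)(F)F)C(F)(F)F)=C/CC=C(C)C | intermediate (not isolated)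
5 | O-boryl carboxylate of acid 6 (rearranged boron ester) | CC(C)=CCC[C@](C)([C@@H](CC=C(C)C)C(=O)OB1N(S(=O)(=O)c2cc(cc(c2)C(F)(F)F)C(F)(F)F)[C@H](c2ccccc2)[C@@H](c2ccccc2)N1S(=O)(=O)c1cc(cc(c1)C(F)(F)F)C(F)(F)F)C=C | intermediate (not isolated)
6 | (2R,3S)-3-ethenyl-3,7-dimethyl-2-(3-methylbut-2-en-1-yl)oct-6-enoic acid | CC(C)=CCC[C@](C)([C@@H](CC=C(C)C)C(=O)O)C=C | intermediate (not isolated)
7 | methyl (2R,3S)-3-ethenyl-3,7-dimethyl-2-(3-methylbut-2-en-1-yl)oct-6-enoate | CC(C)=CCC[C@](C)([C@@H](CC=C(C)C)C(=O)OC)C=C | intermediate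
8 | methyl (2R,3R)-3-acetyl-3,7-dimethyl-2-(3-methylbut-2-en-1-yl)oct-6-enoate | CC(C)=CCC[C@](C)([C@@H](CC=C(C)C)C(=O)OC)C(C)=O | intermediate
9 | potassium enolate of 8 (methyl side) | CC(C)=CCC[C@](C)([C@@H](CC=C(C)C)C(=O)OC)C(=C)[O-].[K+] | intermediate (not isolated)
10 | enol triflate: methyl 3,7-dimethyl-2-(3-methylbut-2-en-1-yl)-3-[1-(trifluoromethylsulfonyloxy)ethenyl]oct-6-enoate, C7/C8 as in 7 | CC(C)=CCC[C@](C)([C@@H](CC=C(C)C)C(=O)OC)C(=C)OS(=O)(=O)C(F)(F)F | intermediate
11 | primary alcohol (C6 CH2OH, C1 enol triflate) | CC(C)=CCC[C@](C)([C@@H](CC=C(C)C)CO)C(=C)OS(=O)(=O)C(F)(F)F | intermediate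
12 | primary iodide (C6 CH2I, C1 enol triflate) | CC(C)=CCC[C@](C)([C@@H](CC=C(C)C)CI)C(=C)OS(=O)(=O)C(F)(F)F | intermediate
13 | ethyl acetoacetate | CCOC(=O)CC(C)=O | starting material
14 | sodium enolate of ethyl acetoacetate | CCOC(=O)C=C(C)[O-].[Na+] | intermediate (not isolated)
15 | keto ester (C5 bears acetyl and CO2Et; C5 epimers) | CC(C)=CCC[C@](C)([C@@H](CC=C(C)C)CC(C(C)=O)C(=O)OCC)C(=C)OS(=O)(=O)C(F)(F)F | intermediate
16 | 1,3-diol (C9 CH2OH, C4 CH(OH)CH3; diastereomers) | CC(C)=CCC[C@](C)([C@@H](CC=C(C)C)CC(CO)C(C)O)C(=C)OS(=O)(=O)C(F)(F)F | intermediate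
17 | isobutyraldehyde (2-methylpropanal) | CC(C)C=O | starting material
18 | triol (C1 as C(=CH2)CH(OH)i-Pr; diastereomers) | CC(C)=CCC[C@](C)([C@@H](CC=C(C)C)CC(CO)C(C)O)C(=C)C(O)C(C)C | intermediate
19 | 2-formyl ketone enone (C9 CHO, C4 acetyl, C1 α-methylene isopropyl ketone) | CC(C)=CCC[C@](C)([C@@H](CC=C(C)C)CC(C=O)C(C)=O)C(=C)C(=O)C(C)C | intermediate
20 | acyclic (E)-bis(triethylsilyloxy)diene enone, cycloaddition precursor | CC(C)=CCC[C@](C)([C@@H](CC=C(C)C)C/C(=C\O[Si](CC)(CC)CC)C(=C)O[Si](CC)(CC)CC)C(=C)C(=O)C(C)C | intermediate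
21 | bicyclo[3.3.1]nonene with C4=C5 bridgehead silyl enol ether, C9–OSiEt3 cis to C8 | CC(C)=CCC[C@]1(C)[C@@H](CC=C(C)C)CC2=C(O[Si](CC)(CC)CC)CC[C@@]1(C(=O)C(C)C)[C@@H]2O[Si](CC)(CC)CC | intermediate
22 | prenyl bromide (1-bromo-3-methylbut-2-ene) | CC(C)=CCBr | starting material
23 | C5-prenyl C4 ketone, C9–OSiEt3 | CC(C)=CCC[C@]1(C)[C@@H](CC=C(C)C)C[C@@]2(CC=C(C)C)[C@@H](O[Si](CC)(CC)CC)[C@]1(C(=O)C(C)C)CCC2=O | intermediate
24 | C4 trimethylsilyl enol ether (C3=C4) | CC(C)=CCC[C@]1(C)[C@@H](CC=C(C)C)C[C@@]2(CC=C(C)C)[C@@H](O[Si](CC)(CC)CC)[C@]1(C(=O)C(C)C)CC=C2O[Si](C)(C)C | intermediate (not isolated)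
25 | C2=C3 enone (C4 ketone) | CC(C)=CCC[C@]1(C)[C@@H](CC=C(C)C)C[C@@]2(CC=C(C)C)[C@@H](O[Si](CC)(CC)CC)[C@]1(C(=O)C(C)C)C=CC2=O | intermediate
26 | C2 pinacol boronate (β-boryl ketone) | CC(C)=CCC[C@]1(C)[C@@H](CC=C(C)C)C[C@@]2(CC=C(C)C)[C@@H](O[Si](CC)(CC)CC)[C@]1(C(=O)C(C)C)C(B3OC(C)(C)C(C)(C)O3)CC2=O | intermediate (not isolated)
27 | C2 carbinol (β-hydroxy ketone), C9–OSiEt3 | CC(C)=CCC[C@]1(C)[C@@H](CC=C(C)C)C[C@@]2(CC=C(C)C)[C@@H](O[Si](CC)(CC)CC)[C@]1(C(=O)C(C)C)C(O)CC2=O | intermediate
28 | C2,C9 diol | CC(C)=CCC[C@]1(C)[C@@H](CC=C(C)C)C[C@@]2(CC=C(C)C)[C@@H](O)[C@]1(C(=O)C(C)C)C(O)CC2=O | intermediate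
29 | target, (1R,5R,7S,8R)-4-hydroxy-8-methyl-5,7-bis(3-methylbut-2-en-1-yl)-8-(4-methylpent-3-en-1-yl)-1-(2-methylpropanoyl)bicyclo[3.3.1]non-3-ene-2,9-dione (route numbering) | CC(C)=CCC[C@]1(C)[C@@H](CC=C(C)C)C[C@@]2(CC=C(C)C)C(=O)[C@]1(C(=O)C(C)C)C(=O)C=C2O | target

**Step count**

Total steps: 17. Longest linear sequence: 17 (from geraniol; 2, 13, 17 and 22 are purchased).

**Steps most likely to fail**

Step 12 (cycloaddition). The second bond may not form at the congested, fully substituted C1. The diene could then be consumed by an inverse-demand hetero-Diels–Alder reaction with the enone, by silyl transfer or by oligomerisation at the temperature required.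

Fallback, known chemistry, from iodide 12 back to ketone 23. Nozaki–Hiyama–Kishi coupling of 12 with 17 (CrCl2, NiCl2 cat., DMF) should give iodo allylic alcohol F1, and Dess–Martin oxidation iodo enone F2. The diene partner is made separately. C-Prenylation of 13 with 22 (NaH, THF) gives ethyl 2-acetyl-5-methylhex-4-enoate F3. LiAlH4 reduction gives diol F4, Swern oxidation gives 2-formyl ketone F5, and Et3SiOTf/Et3N gives 2-prenyl bis(silyloxy)diene F6. An intermolecular Diels–Alder reaction of F2 with F6 (PhMe, 80–110 °C) forms the same C2–C3 and C1–C9 bonds and gives cyclohexene F7. Cleavage of its silyl enol ether with (Me2N)3S+ Me3SiF2− then lets the C5 enolate close ring B by intramolecular alkylation at C6, which gives 23. The cost is that C1 is set under acyclic control next to C8, so the C1 epimer must be removed. A C9 epimer would be harmless since C9 ends as a ketone.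

Step 13 (bridgehead prenylation). Proton transfer from C3–H of the product to the strained enolate would scramble the enolate. O-alkylation, or premature loss of the C9 silyl group followed by retro-aldol opening, could also compete.

Fallback, from 21 back to 23, with no basic enolate. N-Iodosuccinimide (THF, −78 °C) converts the bridgehead enol ether into bridgehead iodo ketone F8. Keck allylation (allyltributylstannane, AIBN, PhH, 80 °C) gives C5-allyl ketone F9. Cross-metathesis with 2-methyl-2-butene (second-generation Grubbs catalyst, CH2Cl2, 40 °C) turns allyl into prenyl and gives 23.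

Step 7 (acetoacetate alkylation). SN2 displacement at the β-branched C6 may be slow, which would allow O-alkylation, elimination or attack on the enol triflate during long heating.

Fallback, from alcohol 11 back to keto ester 15. Dess–Martin oxidation gives aldehyde F10. Knoevenagel condensation with 13 (TiCl4, pyridine, THF, 0 °C, chosen to limit epimerisation at C7) gives alkylidene acetoacetate F11. 1,4-Reduction with LiBH(s-Bu)3 (THF, −78 °C) gives 15.

**Further compounds**

F1 | step 12 | iodo allylic alcohol | CC(C)=CCC[C@](C)([C@@H](CC=C(C)C)CI)C(=C)C(O)C(C)C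
F2 | step 12 | iodo enone | CC(C)=CCC[C@](C)([C@@H](CC=C(C)C)CI)C(=C)C(=O)C(C)C
F3 | step 12 | ethyl 2-acetyl-5-methylhex-4-enoate | CCOC(=O)C(CC=C(C)C)C(C)=O
F4 | step 12 | 2-(3-methylbut-2-en-1-yl)butane-1,3-diol | CC(O)C(CO)CC=C(C)C
F5 | step 12 | 2-acetyl-5-methylhex-4-enal (2-formyl ketone) | CC(=O)C(C=O)CC=C(C)C
F6 | step 12 | (1E)-2-prenyl-1,3-bis(triethylsilyloxy)buta-1,3-diene | CC(C)=CC/C(=C\O[Si](CC)(CC)CC)C(=C)O[Si](CC)(CC)CC
F7 | step 12 | intermolecular cycloadduct (cyclohexene silyl enol ether with C6 iodide) | CC(C)=CCC[C@](C)([C@@H](CC=C(C)C)CI)[C@@]1(C(=O)C(C)C)CCC(O[Si](CC)(CC)CC)=C(CC=C(C)C)[C@H]1O[Si](CC)(CC)CC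
F8 | step 13 | bridgehead (C5) iodo ketone | CC(C)=CCC[C@]1(C)[C@@H](CC=C(C)C)C[C@@]2(I)[C@@H](O[Si](CC)(CC)CC)[C@]1(C(=O)C(C)C)CCC2=O
F9 | step 13 | C5-allyl ketone | CC(C)=CCC[C@]1(C)[C@@H](CC=C(C)C)C[C@@]2(CC=C)[C@@H](O[Si](CC)(CC)CC)[C@]1(C(=O)C(C)C)CCC2=O
F10 | step 7 | C6 aldehyde | CC(C)=CCC[C@](C)([C@@H](CC=C(C)C)C=O)C(=C)OS(=O)(=O)C(F)(F)F
F11 | step 7 | alkylidene acetoacetate (E/Z mixture) | CC(C)=CCC[C@](C)([C@@H](CC=C(C)C)C=C(C(C)=O)C(=O)OCC)C(=C)OS(=O)(=O)C(F)(F)F
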